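The benzene ring of the phthalide is disconnected at C3a–C4 and C7–C7a. That ring carries methoxy groups on C5 and C7, the lactone carbonyl C1 on C7a and the stereogenic carbinol C3 on C3a, a pattern that maps onto 1,3-dimethoxycyclohexa-1,3-diene and a 4-silyloxy-2-ynoate. One thermal operation, a Diels–Alder addition followed by extrusion of ethylene (Alder–Rickert), builds the complete arene with all four substituents placed. The ynoate partner already holds the S carbinol, set by catalytic aldehyde alkynylation, and the whole C1'–C16' diketone chain, released from a 2,5-dialkylfuran. Desilylation with lactonisation then gives the target.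

Key step: step 8

Assumption: (R)-BINOL is taken as the antipode whose titanium complex directs alkynyl transfer to the Re face of an unbranched aliphatic aldehyde, the face that leads to the S carbinol; if the sense is opposite, (S)-BINOL is used and nothing else changes.

Design notes: Birch reduction of 1,3-dimethoxybenzene delivers the skipped 1,5-dimethoxycyclohexa-1,4-diene, not the conjugated diene that the cycloaddition needs, so a base-mediated conjugation (step 7) is part of the route. The free hydroxyl of 12-bromododecan-1-ol consumes one equivalent of organolithium, so step 1 uses the furyllithium in excess.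

Step 1
Reactants: 1 2-methylfuran; 2 12-bromododecan-1-ol
Product: 5 12-(5-methylfuran-2-yl)dodecan-1-ol, via 5-methyl-2-furyllithium 3 (not isolated), via lithium 12-bromododecan-1-olate 4 (not isolated)
Conditions: 1 (2.5 equiv), n-BuLi (2.3 equiv), THF, 0 °C → rt; then 2 (1.0 equiv), THF, 0 °C → rt; H2O work-up
Reagents that add atoms: none
Why: Lithiation of the furan at its free α-position followed by SN2 alkylation of the primary bromide should form the C–C bond, the first equivalent of 3 merely turning the hydroxyl of 2 into an inert lithium alkoxide.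

Step 2
Reactants: 5 12-(5-methylfuran-2-yl)dodecan-1-ol
Product: 6 17-hydroxyheptadecane-2,5-dione
Conditions: 2 M aq H2SO4, 1,4-dioxane, 85 °C
Reagents that add atoms: water, O
Why: Acid-catalysed hydrolytic ring opening of a 2,5-dialkylfuran (the reverse of a Paal–Knorr furan synthesis) should unmask the 1,4-diketone, while the primary alcohol is inert to aqueous acid free of carboxylic acids.

Step 3
Reactants: 6 17-hydroxyheptadecane-2,5-dione
Product: 7 13,16-dioxoheptadecanal
Conditions: TEMPO (10 mol%), PhI(OAc)2 (1.1 equiv), CH2Cl2, rt
Reagents that add atoms: none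
Why: Oxoammonium-mediated (TEMPO) oxidation of a primary alcohol should stop at the aldehyde under near-neutral conditions that leave the enolisable 1,4-diketone untouched.

Step 4
Reactants: 7 13,16-dioxoheptadecanal; 8 methyl propiolate
Product: 10 methyl (S)-4-hydroxy-16,19-dioxoicos-2-ynoate, via ethylzinc alkynylide 9 (not isolated)
Conditions: 8 (4 equiv), ZnEt2 (4 equiv), (R)-BINOL (40 mol%), HMPA (2 equiv), CH2Cl2, rt, 16 h; Ti(OiPr)4 (1 equiv), 1 h; then 7, rt; 1 M HCl work-up
Reagents that add atoms: none
Why: BINOL–titanium-promoted catalytic asymmetric alkynylzinc addition should take place at the aldehyde far faster than at either ketone, and the stereocentre is set by reagent control, the (R)-BINOL–titanium complex delivering the alkynyl group to the Re face of the aldehyde to give the S carbinol.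

Step 5
Reactants: 10 methyl (S)-4-hydroxy-16,19-dioxoicos-2-ynoate
Product: 11 methyl (S)-4-(tert-butyldimethylsilyloxy)-16,19-dioxoicos-2-ynoate
Conditions: TBSCl, imidazole, DMF, 0 °C → rt
Reagents that add atoms: tert-butyldimethylsilyl chloride (TBSCl), CC(C)(C)[Si](C)(C)Cl
Why: Imidazole-mediated silylation of a secondary alcohol uses a base too weak to isomerise the γ-hydroxy ynoate, and it does not touch the C–O bond of the stereocentre.

Step 6
Reactants: 12 1,3-dimethoxybenzene
Product: 13 1,5-dimethoxycyclohexa-1,4-diene
Conditions: Li, liq. NH3, THF, t-BuOH, −78 → −33 °C; MeOH then H2O, pentane extraction (no acid)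
Reagents that add atoms: none
Why: Birch reduction of a 1,3-dialkoxyarene should leave both residual double bonds on the oxygen-bearing carbons, giving the skipped bis(enol ether).

Step 7
Reactants: 13 1,5-dimethoxycyclohexa-1,4-diene
Product: 14 1,3-dimethoxycyclohexa-1,3-diene
Conditions: KOtBu (0.3 equiv), DMSO, rt; H2O/pentane, distillation
Reagents that add atoms: none
Why: Base-mediated prototropic isomerisation through the pentadienyl anion (deprotonation at the doubly allylic CH2 between the two enol ethers) should move one double bond into conjugation; the conjugated diene is expected to predominate at equilibrium, and residual 13 is an inert diluent in step 8.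

Step 8
Reactants: 11 methyl (S)-4-(tert-butyldimethylsilyloxy)-16,19-dioxoicos-2-ynoate; 14 1,3-dimethoxycyclohexa-1,3-diene
Product: 16 methyl 2-[(S)-1-(tert-butyldimethylsilyloxy)-13,16-dioxoheptadecyl]-4,6-dimethoxybenzoate, via bicyclo[2.2.2]octadiene adduct 15 (not isolated)
Conditions: 14 (4 equiv), neat, BHT (cat.), base-washed sealed tube, argon, 120 °C then 185 °C
Reagents that add atoms: none
Why: The electron-rich diene 14 adds thermally across the ester-activated triple bond of 11 in a normal-demand [4+2] cycloaddition with an unsymmetrical transition state, the bond from the free diene terminus to the ynoate β-carbon being the more advanced; the resulting bicyclo[2.2.2]octadiene 15 then loses its saturated two-carbon bridge as ethylene by a retro-Diels–Alder reaction, pulled forward by aromatisation and by escape of the gas. The closest known reaction type is the Alder–Rickert synthesis of 6-substituted 2,4-dimethoxybenzoates from this diene and 2-alkynoates. The benzene ring (C3a, C4, C5, C6, C7, C7a) is closed in the one intermolecular, suprafacial cycloaddition that forms C3a–C4 and C7–C7a, not by a separate cyclisation. No stereocentre is created, since the bridgehead centres of 15 (formed as a mixture) disappear on aromatisation, and the S centre at C3 set in step 4 is a spectator held in place by the neutral medium and by the silyl ether, which blocks propargylic isomerisation. The step needs regiocontrol, supplied by polarity matching: the unsubstituted diene terminus, the carbon made most nucleophilic by both methoxy groups, bonds to the β-carbon bearing C3, so the methoxy-bearing terminus ends as C7 beside the ester carbon C7a. The remote ketones are not dienophiles for an enol ether diene without acid, and the excess of 14, the radical inhibitor and the base-washed vessel guard against its acid and thermal lability.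

Step 9
Reactants: 16 methyl 2-[(S)-1-(tert-butyldimethylsilyloxy)-13,16-dioxoheptadecyl]-4,6-dimethoxybenzoate
Product: 18 CJ-13,103 [(S)-3-(12,15-dioxohexadecyl)-5,7-dimethoxyisobenzofuran-1(3H)-one], via hydroxy ester 17 (not isolated)
Conditions: 48% aq HF, MeCN, 0 °C → rt
Reagents that add atoms: none
Why: Cleavage of the silyl ether by HF frees the C3 hydroxyl, which should close onto the neighbouring methyl ester by 5-exo-trig acyl substitution (lactonisation) with loss of methanol; the C3–O bond is never broken, so the S configuration is retained, and the mildly acidic medium spares the 1,4-diketone.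

Compound list
1 | 2-methylfuran | Cc1ccco1 | starting material
2 | 12-bromododecan-1-ol | OCCCCCCCCCCCCBr | starting material
3 | 5-methyl-2-furyllithium | [Li]c1ccc(C)o1 | intermediate
4 | lithium 12-bromododecan-1-olate | [Li+].[O-]CCCCCCCCCCCCBr | intermediate
5 | 12-(5-methylfuran-2-yl)dodecan-1-ol | Cc1ccc(CCCCCCCCCCCCO)o1 | intermediate
6 | 17-hydroxyheptadecane-2,5-dione | CC(=O)CCC(=O)CCCCCCCCCCCCO | intermediate
7 | 13,16-dioxoheptadecanal | CC(=O)CCC(=O)CCCCCCCCCCCC=O | intermediate
8 | methyl propiolate | COC(=O)C#C | starting material
9 | ethyl(3-methoxy-3-oxoprop-1-yn-1-yl)zinc | CC[Zn]C#CC(=O)OC | intermediate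
10 | methyl (S)-4-hydroxy-16,19-dioxoicos-2-ynoate | COC(=O)C#C[C@H](CCCCCCCCCCCC(=O)CCC(C)=O)O | intermediate
11 | methyl (S)-4-(tert-butyldimethylsilyloxy)-16,19-dioxoicos-2-ynoate | COC(=O)C#C[C@H](CCCCCCCCCCCC(=O)CCC(C)=O)O[Si](C)(C)C(C)(C)C | intermediate
12 | 1,3-dimethoxybenzene | COc1cccc(OC)c1 | starting material
13 | 1,5-dimethoxycyclohexa-1,4-diene | COC1=CCC=C(OC)C1 | intermediate
14 | 1,3-dimethoxycyclohexa-1,3-diene | COC1=CC(OC)=CCC1 | intermediate
15 | methyl 3-[(S)-1-(tert-butyldimethylsilyloxy)-13,16-dioxoheptadecyl]-1,5-dimethoxybicyclo[2.2.2]octa-2,5-diene-2-carboxylate (both bridgehead diastereomers) | COC(=O)C1=C([C@H](CCCCCCCCCCCC(=O)CCC(C)=O)O[Si](C)(C)C(C)(C)C)C2CCC1(OC)C=C2OC | intermediate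
16 | methyl 2-[(S)-1-(tert-butyldimethylsilyloxy)-13,16-dioxoheptadecyl]-4,6-dimethoxybenzoate | COc1cc(OC)c(C(=O)OC)c(c1)[C@H](CCCCCCCCCCCC(=O)CCC(C)=O)O[Si](C)(C)C(C)(C)C | intermediate
17 | methyl 2-[(S)-1-hydroxy-13,16-dioxoheptadecyl]-4,6-dimethoxybenzoate | COc1cc(OC)c(C(=O)OC)c(c1)[C@H](CCCCCCCCCCCC(=O)CCC(C)=O)O | intermediate
18 | CJ-13,103, (S)-3-(12,15-dioxohexadecyl)-5,7-dimethoxyisobenzofuran-1(3H)-one | COc1cc(OC)c2c(c1)[C@H](CCCCCCCCCCCC(=O)CCC(C)=O)OC2=O | target

Total step count: 9. Longest linear sequence: 7 steps (steps 1, 2, 3, 4, 5, 8, 9); steps 6 and 7 form the two-step diene arm.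

Steps most likely to fail

Step 8. The electron-rich diene may aromatise or polymerise before it adds to the hindered ynoate, or the adduct may not expel ethylene below the temperature at which the silyl ether or the diketone chain begins to degrade. The fallback sets out from 11 and forms the arene by loss of methanol instead of ethylene. The ynoate is heated in toluene at 80–110 °C with the acyclic vinylketene acetal 1,3-dimethoxy-1-(trimethylsilyloxy)buta-1,3-diene F1, made from commercial methyl (E)-3-methoxybut-2-enoate with LiN(iPr)2 and TMSCl in THF at −78 °C. With the same polarity matching, the Diels–Alder adduct methyl 2-[(S)-1-(tert-butyldimethylsilyloxy)-13,16-dioxoheptadecyl]-4,6-dimethoxy-6-(trimethylsilyloxy)cyclohexa-1,4-diene-1-carboxylate F2 should aromatise by 1,4-loss of methanol to the aryl silyl ether methyl 2-[(S)-1-(tert-butyldimethylsilyloxy)-13,16-dioxoheptadecyl]-4-methoxy-6-(trimethylsilyloxy)benzoate F3. Mild aqueous acid on work-up should then give the salicylate methyl 2-[(S)-1-(tert-butyldimethylsilyloxy)-13,16-dioxoheptadecyl]-6-hydroxy-4-methoxybenzoate F4. O-Methylation (MeI, K2CO3, DMF, rt) returns to the route at 16.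

Step 4. Facial selectivity in the alkynyl transfer to an unbranched aldehyde may be poor, and ethyl transfer from ZnEt2 may compete. The fallback sets out from 7 and sets the stereocentre by reduction instead of addition. The zinc alkynylide 9 is added with racemic BINOL to give racemic methyl 4-hydroxy-16,19-dioxoicos-2-ynoate F5. Dess–Martin periodinane (CH2Cl2, NaHCO3) then gives the ynone methyl 4,16,19-trioxoicos-2-ynoate F6. Midland reduction with (S)-Alpine-Borane (THF, rt) reduces a conjugated ynone far faster than the dialkyl ketones and, by its usual model with the alkynyl group as the small substituent, should deliver the S carbinol, returning to the route at 10.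

Step 1. The lithium alkoxide may aggregate with the furyllithium and slow the substitution, so that alkylation stalls and elimination of HBr competes. The fallback sets out from 2 and masks the hydroxyl. Protection (3,4-dihydro-2H-pyran, PPTS, CH2Cl2) gives 2-[(12-bromododecyl)oxy]tetrahydro-2H-pyran F7. Alkylation of 3 (1.2 equiv, THF) gives 2-{[12-(5-methylfuran-2-yl)dodecyl]oxy}tetrahydro-2H-pyran F8. The aqueous acid of step 2 then opens the furan and cleaves the acetal in the same flask, so the route is rejoined at 6 without a separate deprotection.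

Further compounds
F1 | step 8 | 1,3-dimethoxy-1-(trimethylsilyloxy)buta-1,3-diene | C=C(OC)C=C(OC)O[Si](C)(C)C
F2 | step 8 | methyl 2-[(S)-1-(tert-butyldimethylsilyloxy)-13,16-dioxoheptadecyl]-4,6-dimethoxy-6-(trimethylsilyloxy)cyclohexa-1,4-diene-1-carboxylate | COC(=O)C1=C([C@H](CCCCCCCCCCCC(=O)CCC(C)=O)O[Si](C)(C)C(C)(C)C)CC(OC)=CC1(OC)O[Si](C)(C)C
F3 | step 8 | methyl 2-[(S)-1-(tert-butyldimethylsilyloxy)-13,16-dioxoheptadecyl]-4-methoxy-6-(trimethylsilyloxy)benzoate | COC(=O)c1c(O[Si](C)(C)C)cc(OC)cc1[C@H](CCCCCCCCCCCC(=O)CCC(C)=O)O[Si](C)(C)C(C)(C)C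
F4 | step 8 | methyl 2-[(S)-1-(tert-butyldimethylsilyloxy)-13,16-dioxoheptadecyl]-6-hydroxy-4-methoxybenzoate | COC(=O)c1c(O)cc(OC)cc1[C@H](CCCCCCCCCCCC(=O)CCC(C)=O)O[Si](C)(C)C(C)(C)C
F5 | step 4 | racemic methyl 4-hydroxy-16,19-dioxoicos-2-ynoate | COC(=O)C#CC(O)CCCCCCCCCCCC(=O)CCC(C)=O
F6 | step 4 | methyl 4,16,19-trioxoicos-2-ynoate | COC(=O)C#CC(=O)CCCCCCCCCCCC(=O)CCC(C)=O
F7 | step 1 | 2-[(12-bromododecyl)oxy]tetrahydro-2H-pyran | BrCCCCCCCCCCCCOC1CCCCO1
F8 | step 1 | 2-{[12-(5-methylfuran-2-yl)dodecyl]oxy}tetrahydro-2H-pyran | Cc1ccc(CCCCCCCCCCCCOC2CCCCO2)o1
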